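**Retrosynthetic overview**

1. Target 23 is cut at the C4 ester into diol 18 and protected 4-hydroxybenzoic acid 21. Diol 18 comes from enone 15 (C4=O, C3=C3a) by reagent-controlled reduction (C4), hydroxyl-directed epoxidation (C3) and titanium-mediated reductive epoxide opening (C3a–H, trans ring fusion).
2. The seven-membered ring is closed second, by ring-closing metathesis at C6=C7 (14 to 15). Triene 14 comes from cyclopentanone phosphonate 9 by olefination with aldehyde 11 (C3a–C4), isopropyl addition and oxidative 1,3-transposition.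
3. The five-membered ring is closed first, in the key step. An anionic (3+2) annulation joins the 1,3-dianion of phosphonate 5 (C2–C3–C3a) to the chiral γ-bromo enoate 4 (C1, C8a with its methyl, C8, C7). It forms C1–C2 and C3a–C8a in one flask, and the 8-phenylmenthyl ester sets the quaternary C8a.
4. Enabling feature: the only heteroatom on the five-membered ring sits on C3, between C2 and C3a, so C3 as a ketone makes both neighbours nucleophilic. The quaternary C8a and its seven-ring neighbours C8 and C7 map onto the β-carbon, α-carbon and carbonyl carbon of an enoate whose γ-carbon is C1.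

Key step: step 3

Remark: azulene numbering of the target is used for all intermediates (C1 and C2 ring CH2; C3 carbinol carbon with isopropyl; C3a ring-fusion CH; C4 acylated carbinol carbon; C6 methyl-bearing alkene carbon; C8a quaternary carbon with methyl); centres that are erased later are carried as mixtures.

**Route**

Step 1
Reactants: 1 5-methyl-2-(2-phenylpropan-2-yl)cyclohexan-1-ol (8-phenylmenthol, the enantiomer that gives the R centre at C8a in step 3); 2 3-methylbut-2-enoyl chloride
Product: 3 5-methyl-2-(2-phenylpropan-2-yl)cyclohexyl 3-methylbut-2-enoate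
Conditions: n-BuLi, THF, −78 °C; then 2, −78 °C to rt
Reagents that add atoms: none
Why: O-acylation of the lithium alkoxide (ester formation) avoids amine-induced deconjugation of the acid chloride; no stereocentre is touched.

Step 2
Reactants: 3 5-methyl-2-(2-phenylpropan-2-yl)cyclohexyl 3-methylbut-2-enoate
Product: 4 5-methyl-2-(2-phenylpropan-2-yl)cyclohexyl (2E)-4-bromo-3-methylbut-2-enoate
Conditions: NBS, AIBN (cat.), PhCF3, 85 °C; chromatographic separation of the (2E) isomer
Reagents that add atoms: N-bromosuccinimide, O=C1CCC(=O)N1Br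
Why: Wohl–Ziegler allylic bromination should give both γ-bromides; the (2E) isomer needed for the facial model of step 3 is separated, and no stereocentre is formed.

Step 3
Reactants: 5 dimethyl (2-oxopropyl)phosphonate; 4 5-methyl-2-(2-phenylpropan-2-yl)cyclohexyl (2E)-4-bromo-3-methylbut-2-enoate
Product: 7 5-methyl-2-(2-phenylpropan-2-yl)cyclohexyl 2-[(1R)-2-(dimethoxyphosphoryl)-1-methyl-3-oxocyclopentyl]acetate, via open-chain keto phosphonate enolate 6 (not isolated)
Conditions: 5, NaH, THF, 0 °C; n-BuLi, 0 °C; 4, −78 to 0 °C; then rt to 40 °C; aq. NH4Cl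
Reagents that add atoms: none
Why: NaH and then n-BuLi convert 5 into its 1,3-dianion, whose terminal carbon (C2) displaces the allylic bromide of 4 (SN2) to form C1–C2 and give enolate 6; the phosphonate-stabilised carbon C3a of 6 then adds to the β-carbon C8a of the tethered enoate (intramolecular Michael addition), which forms C3a–C8a and the quaternary centre, and proton transfer from the acidic C3a–H to the ester enolate makes the closure irreversible. The closest known reaction type is the γ-alkylation of β-keto phosphonate or acetoacetate dianions followed by Michael ring closure onto an enoate (anionic (3+2) annulation). The cyclopentanone ring closes in the 5-exo-trig mode; closure through oxygen is reversible and should drain into the carbon-bonded product. C8a is controlled by the auxiliary: the phenyl ring of the 8-phenylmenthyl ester stacks over one face of the s-trans (E)-enoate, and the enantiomer used is the one with which C3a should attack the open Re face of C8a and give the R configuration, while C3a itself is a labile centre that is erased in step 6. The step needs γ- before α-reactivity (secured by the dianion, whose terminal carbanion is the more reactive site), substitution at the primary allylic bromide instead of attack on the ester (secured by the hindered ester) and a geometrically pure (E)-enoate (secured in step 2).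

Step 4
Reactants: 7 5-methyl-2-(2-phenylpropan-2-yl)cyclohexyl 2-[(1R)-2-(dimethoxyphosphoryl)-1-methyl-3-oxocyclopentyl]acetate
Product: 9 dimethyl [(2R)-2-methyl-5-oxo-2-(prop-2-en-1-yl)cyclopentyl]phosphonate, via keto aldehyde 8 (not isolated)
Conditions: NaH, THF, 0 °C; i-Bu2AlH, toluene, −78 °C; then Ph3P=CH2 (from Ph3PCH3Br and KN(SiMe3)2), THF, −78 °C to rt
Reagents that add atoms: methylenetriphenylphosphorane, C=P(c1ccccc1)(c1ccccc1)c1ccccc1
Why: The sodium enolate of the β-keto phosphonate shields the ketone while i-Bu2AlH reduces the ester to the aldehyde level, and Wittig methylenation of aldehyde 8 gives the allyl group (C8–C7=CH2); auxiliary 1 is recovered and C8a is untouched.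

Step 5
Reactants: 10 3-methylbut-3-en-1-ol
Product: 11 3-methylbut-3-enal
Conditions: Dess–Martin periodinane, NaHCO3, CH2Cl2, 0 °C
Reagents that add atoms: none
Why: Buffered Dess–Martin oxidation should give the β,γ-unsaturated aldehyde without moving the double bond into conjugation; the volatile aldehyde is used as a solution.

Step 6
Reactants: 9 dimethyl [(2R)-2-methyl-5-oxo-2-(prop-2-en-1-yl)cyclopentyl]phosphonate; 11 3-methylbut-3-enal
Product: 12 (3R)-3-methyl-2-(3-methylbut-3-en-1-ylidene)-3-(prop-2-en-1-yl)cyclopentan-1-one (E/Z mixture)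
Conditions: NaH, THF, 0 °C; then 11, −20 to 0 °C
Reagents that add atoms: none
Why: Horner–Wadsworth–Emmons olefination of the cyclic β-keto phosphonate removes the activating group and attaches C4–C6; the alkene geometry is irrelevant because the double bond is moved into the ring in step 8.

Step 7
Reactants: 12 (3R)-3-methyl-2-(3-methylbut-3-en-1-ylidene)-3-(prop-2-en-1-yl)cyclopentan-1-one (E/Z mixture)
Product: 13 (3R)-3-methyl-2-(3-methylbut-3-en-1-ylidene)-1-(propan-2-yl)-3-(prop-2-en-1-yl)cyclopentan-1-ol (isomer mixture)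
Conditions: i-PrMgCl, CeCl3, THF, −78 °C
Reagents that add atoms: isopropylmagnesium chloride, CC(C)[Mg]Cl
Why: Organocerium 1,2-addition to a hindered, enolisable enone; the configuration of the new carbinol is irrelevant because it is destroyed in step 8.

Step 8
Reactants: 13 (3R)-3-methyl-2-(3-methylbut-3-en-1-ylidene)-1-(propan-2-yl)-3-(prop-2-en-1-yl)cyclopentan-1-ol (isomer mixture)
Product: 14 3-methyl-1-[(5R)-5-methyl-2-(propan-2-yl)-5-(prop-2-en-1-yl)cyclopent-1-en-1-yl]but-3-en-1-one
Conditions: C5H5NH[CrO3Cl] (pyridinium chlorochromate), 4 Å molecular sieves, CH2Cl2, rt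
Reagents that add atoms: pyridinium chlorochromate, [O-][Cr](=O)(=O)Cl.c1cc[nH+]cc1
Why: Babler–Dauben oxidative transposition: the tertiary allylic chromate ester undergoes a 1,3-shift and oxidation, which places the carbonyl on C4 and the tetrasubstituted double bond at C3=C3a with isopropyl on C3.

Step 9
Reactants: 14 3-methyl-1-[(5R)-5-methyl-2-(propan-2-yl)-5-(prop-2-en-1-yl)cyclopent-1-en-1-yl]but-3-en-1-one
Product: 15 (8aR)-6,8a-dimethyl-3-(propan-2-yl)-1,2,8,8a-tetrahydroazulen-4(5H)-one
Conditions: second-generation Grubbs catalyst (H2IMes)(PCy3)Cl2Ru=CHPh (5 mol%), CH2Cl2, 40 °C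
Reagents that add atoms: none
Why: Ring-closing metathesis between the allyl group on quaternary C8a and the methallyl terminus should form the trisubstituted C6=C7 bond and the seven-membered ring; the conjugated tetrasubstituted alkene is inert and no stereocentre is involved.

Step 10
Reactants: 15 (8aR)-6,8a-dimethyl-3-(propan-2-yl)-1,2,8,8a-tetrahydroazulen-4(5H)-one
Product: 16 (4R,8aR)-6,8a-dimethyl-3-(propan-2-yl)-1,2,4,5,8,8a-hexahydroazulen-4-ol
Conditions: (S)-2-methyl-CBS-oxazaborolidine (20 mol%), catecholborane, toluene, −78 °C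
Reagents that add atoms: none
Why: Corey–Bakshi–Shibata reduction under reagent control: with the fully substituted alkenyl side as the large group, the (S)-catalyst should give the (4R) alcohol (hydroxyl cis to the C8a methyl); catecholborane at low temperature leaves the trisubstituted alkene untouched.

Step 11
Reactants: 16 (4R,8aR)-6,8a-dimethyl-3-(propan-2-yl)-1,2,4,5,8,8a-hexahydroazulen-4-ol
Product: 17 (3R,3aS,4R,8aR)-3,3a-epoxy-6,8a-dimethyl-3-(propan-2-yl)-1,2,3,3a,4,5,8,8a-octahydroazulen-4-ol
Conditions: VO(acac)2 (5 mol%), t-BuOOH (1.1 equiv), CH2Cl2, 0 °C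
Reagents that add atoms: tert-butyl hydroperoxide, CC(C)(C)OO
Why: Vanadium-catalysed hydroxyl-directed epoxidation delivers oxygen to the allylic tetrasubstituted alkene on the face of the C4 hydroxyl, which fixes the C3–O bond cis to that hydroxyl (3R); the slower homoallylic C6=C7 alkene is spared by using one equivalent of peroxide.

Step 12
Reactants: 17 (3R,3aS,4R,8aR)-3,3a-epoxy-6,8a-dimethyl-3-(propan-2-yl)-1,2,3,3a,4,5,8,8a-octahydroazulen-4-ol
Product: 18 (3R,3aS,4R,8aR)-6,8a-dimethyl-3-(propan-2-yl)-1,2,3,3a,4,5,8,8a-octahydroazulene-3,4-diol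
Conditions: Cp2TiCl2, Mn dust, THF, rt; then 17 and 1,4-cyclohexadiene, rt; aq. NaH2PO4
Reagents that add atoms: none
Why: Nugent–RajanBabu reductive epoxide opening with trivalent titanium: coordination to the C4 oxygen directs homolysis of the C3a–O bond (2,3-epoxy alcohol to 1,3-diol), and the tertiary C3a radical should take hydrogen from 1,4-cyclohexadiene on the face opposite the C8a methyl and the two titanium alkoxides, which gives the trans ring fusion (3aS) and leaves the C3 hydroxyl in place.

Step 13
Reactants: 19 4-hydroxybenzoic acid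
Product: 21 4-[(tert-butyldimethylsilyl)oxy]benzoic acid, via bis-silylated acid 20 (not isolated)
Conditions: TBSCl, imidazole, DMF, rt; then AcOH, THF, H2O, rt
Reagents that add atoms: tert-butyldimethylsilyl chloride, CC(C)(C)[Si](C)(C)Cl
Why: Exhaustive silylation followed by selective hydrolysis of the labile silyl ester should give the phenol-protected acid.

Step 14
Reactants: 18 (3R,3aS,4R,8aR)-6,8a-dimethyl-3-(propan-2-yl)-1,2,3,3a,4,5,8,8a-octahydroazulene-3,4-diol; 21 4-[(tert-butyldimethylsilyl)oxy]benzoic acid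
Product: 22 (3R,3aS,4R,8aR)-3-hydroxy-6,8a-dimethyl-3-(propan-2-yl)-1,2,3,3a,4,5,8,8a-octahydroazulen-4-yl 4-[(tert-butyldimethylsilyl)oxy]benzoate
Conditions: DCC, DMAP (cat.), CH2Cl2, 0 °C to rt
Reagents that add atoms: none
Why: Steglich esterification should acylate the secondary C4 hydroxyl with retention, while the tertiary C3 hydroxyl is too hindered to react.

Step 15
Reactants: 22 (3R,3aS,4R,8aR)-3-hydroxy-6,8a-dimethyl-3-(propan-2-yl)-1,2,3,3a,4,5,8,8a-octahydroazulen-4-yl 4-[(tert-butyldimethylsilyl)oxy]benzoate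
Product: 23 (3R,3aS,4R,8aR)-3-hydroxy-6,8a-dimethyl-3-(propan-2-yl)-1,2,3,3a,4,5,8,8a-octahydroazulen-4-yl 4-hydroxybenzoate (target)
Conditions: n-Bu4NF, AcOH, THF, 0 °C
Reagents that add atoms: none
Why: Fluoride cleaves the aryl silyl ether; acetic acid buffering protects the benzoate and the tertiary alcohol.

**Compound list**

1 | 5-methyl-2-(2-phenylpropan-2-yl)cyclohexan-1-ol (8-phenylmenthol, one enantiomer; the auxiliary is drawn without stereodescriptors here and in its esters) | CC1CCC(C(C1)O)C(C)(C)c1ccccc1 | starting material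
2 | 3-methylbut-2-enoyl chloride | CC(C)=CC(Cl)=O | starting material
3 | 5-methyl-2-(2-phenylpropan-2-yl)cyclohexyl 3-methylbut-2-enoate | CC1CCC(C(C1)OC(=O)C=C(C)C)C(C)(C)c1ccccc1 | intermediate
4 | 5-methyl-2-(2-phenylpropan-2-yl)cyclohexyl (2E)-4-bromo-3-methylbut-2-enoate | CC1CCC(C(C1)OC(=O)/C=C(\C)CBr)C(C)(C)c1ccccc1 | intermediate
5 | dimethyl (2-oxopropyl)phosphonate | COP(=O)(CC(C)=O)OC | starting material
6 | 5-methyl-2-(2-phenylpropan-2-yl)cyclohexyl (2E)-7-(dimethoxyphosphoryl)-3-methyl-6-oxohept-2-enoate (formed as its enolate) | CC1CCC(C(C1)OC(=O)/C=C(\C)CCC(=O)CP(=O)(OC)OC)C(C)(C)c1ccccc1 | intermediate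
7 | 5-methyl-2-(2-phenylpropan-2-yl)cyclohexyl 2-[(1R)-2-(dimethoxyphosphoryl)-1-methyl-3-oxocyclopentyl]acetate (epimers at the phosphonate carbon) | CC1CCC(C(C1)OC(=O)C[C@@]2(C)CCC(=O)C2P(=O)(OC)OC)C(C)(C)c1ccccc1 | intermediate
8 | 2-[(1R)-2-(dimethoxyphosphoryl)-1-methyl-3-oxocyclopentyl]acetaldehyde | O=CC[C@@]1(C)CCC(=O)C1P(=O)(OC)OC | intermediate
9 | dimethyl [(2R)-2-methyl-5-oxo-2-(prop-2-en-1-yl)cyclopentyl]phosphonate | C=CC[C@@]1(C)CCC(=O)C1P(=O)(OC)OC | intermediate
10 | 3-methylbut-3-en-1-ol | CC(=C)CCO | starting material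
11 | 3-methylbut-3-enal | CC(=C)CC=O | intermediate
12 | (3R)-3-methyl-2-(3-methylbut-3-en-1-ylidene)-3-(prop-2-en-1-yl)cyclopentan-1-one (E/Z mixture) | C=CC[C@@]1(C)CCC(=O)C1=CCC(C)=C | intermediate
13 | (3R)-3-methyl-2-(3-methylbut-3-en-1-ylidene)-1-(propan-2-yl)-3-(prop-2-en-1-yl)cyclopentan-1-ol (isomer mixture) | C=CC[C@@]1(C)CCC(O)(C(C)C)C1=CCC(C)=C | intermediate
14 | 3-methyl-1-[(5R)-5-methyl-2-(propan-2-yl)-5-(prop-2-en-1-yl)cyclopent-1-en-1-yl]but-3-en-1-one | C=CC[C@@]1(C)CCC(C(C)C)=C1C(=O)CC(C)=C | intermediate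
15 | (8aR)-6,8a-dimethyl-3-(propan-2-yl)-1,2,8,8a-tetrahydroazulen-4(5H)-one | CC1=CC[C@@]2(C)CCC(C(C)C)=C2C(=O)C1 | intermediate
16 | (4R,8aR)-6,8a-dimethyl-3-(propan-2-yl)-1,2,4,5,8,8a-hexahydroazulen-4-ol | CC1=CC[C@@]2(C)CCC(C(C)C)=C2[C@H](O)C1 | intermediate
17 | (3R,3aS,4R,8aR)-3,3a-epoxy-6,8a-dimethyl-3-(propan-2-yl)-1,2,3,3a,4,5,8,8a-octahydroazulen-4-ol | CC1=CC[C@@]2(C)CC[C@]3(C(C)C)O[C@]23[C@H](O)C1 | intermediate
18 | (3R,3aS,4R,8aR)-6,8a-dimethyl-3-(propan-2-yl)-1,2,3,3a,4,5,8,8a-octahydroazulene-3,4-diol | CC1=CC[C@@]2(C)CC[C@@](O)(C(C)C)[C@@H]2[C@H](O)C1 | intermediate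
19 | 4-hydroxybenzoic acid | OC(=O)c1ccc(O)cc1 | starting material
20 | tert-butyldimethylsilyl 4-[(tert-butyldimethylsilyl)oxy]benzoate | CC(C)(C)[Si](C)(C)OC(=O)c1ccc(O[Si](C)(C)C(C)(C)C)cc1 | intermediate
21 | 4-[(tert-butyldimethylsilyl)oxy]benzoic acid | CC(C)(C)[Si](C)(C)Oc1ccc(C(=O)O)cc1 | intermediate
22 | (3R,3aS,4R,8aR)-3-hydroxy-6,8a-dimethyl-3-(propan-2-yl)-1,2,3,3a,4,5,8,8a-octahydroazulen-4-yl 4-[(tert-butyldimethylsilyl)oxy]benzoate | CC1=CC[C@@]2(C)CC[C@@](O)(C(C)C)[C@@H]2[C@H](OC(=O)c2ccc(O[Si](C)(C)C(C)(C)C)cc2)C1 | intermediate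
23 | (3R,3aS,4R,8aR)-3-hydroxy-6,8a-dimethyl-3-(propan-2-yl)-1,2,3,3a,4,5,8,8a-octahydroazulen-4-yl 4-hydroxybenzoate (CNP0182249.2) | CC1=CC[C@@]2(C)CC[C@@](O)(C(C)C)[C@@H]2[C@H](OC(=O)c2ccc(O)cc2)C1 | target

**Step count and risks**

Total step count: 15. Longest linear sequence: 13 steps (steps 1, 2, 3, 4, 6, 7, 8, 9, 10, 11, 12, 14, 15).

Steps most likely to fail:

Step 3. The carbon ring closure may be slow against reversible closure through oxygen, the enoate may lose its (E) geometry by γ-deprotonation, or the auxiliary may shield the enoate face too weakly; each would lower the selectivity at C8a. The fallback sets the quaternary centre by catalytic asymmetric conjugate addition. It sets out from aldehyde 11 and comes back to the route at 12. Purchased 3-ethoxycyclopent-2-en-1-one F1 is treated with allylmagnesium bromide (CH2=CHCH2MgBr) and then dilute HCl (Stork–Danheiser sequence) to give 3-(prop-2-en-1-yl)cyclopent-2-en-1-one F2. AlMe3 with catalytic copper thiophene-2-carboxylate Cu(O2CC4H3S) and a BINOL-derived phosphoramidite ligand (the enantiomer that gives the 3R centre) should add methyl and give the aluminium enolate dimethyl{[(3R)-3-methyl-3-(prop-2-en-1-yl)cyclopent-1-en-1-yl]oxy}aluminium F3. Trapping with 11 gives the aldol (3R)-2-(1-hydroxy-3-methylbut-3-en-1-yl)-3-methyl-3-(prop-2-en-1-yl)cyclopentan-1-one F4, and MsCl with Et3N dehydrates F4 to 12.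

Step 12. The tertiary radical may be reduced by a second titanium centre and lose the neighbouring oxygen by elimination, or it may take up hydrogen on the wrong face. The fallback opens the epoxide at the ketone oxidation level. It sets out from epoxy alcohol 17 and comes back at diol 18. Dess–Martin oxidation gives the epoxy ketone (3R,3aR,8aR)-3,3a-epoxy-6,8a-dimethyl-3-(propan-2-yl)-1,2,3,3a,8,8a-hexahydroazulen-4(5H)-one F5. SmI2 in THF/MeOH at −90 °C should cleave the C3a–O bond of the α,β-epoxy ketone and give the β-hydroxy ketone (3R,3aR,8aR)-3-hydroxy-6,8a-dimethyl-3-(propan-2-yl)-1,2,3,3a,8,8a-hexahydroazulen-4(5H)-one F6, whose C3a–H is set by protonation of the samarium enolate opposite the C8a methyl. LiBH(s-Bu)3 in THF at −78 °C should then attack the C4 ketone from the face opposite the C8a methyl and give 18.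

Step 4. Reduction of the hindered ester may be incomplete, or the ketone may be reduced if enolate formation is not complete. The fallback reduces both carbonyl groups and reoxidises. It sets out from 7 and comes back at 9. LiAlH4 in THF at 0 °C reduces ester and ketone to the diol 2-[(1R)-2-(dimethoxyphosphoryl)-3-hydroxy-1-methylcyclopentyl]ethan-1-ol F7, with recovery of auxiliary 1. Dess–Martin periodinane oxidises both alcohols to keto aldehyde 8, which is methylenated with Ph3P=CH2 to give 9.

**Further compounds**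

F1 | step 3 | 3-ethoxycyclopent-2-en-1-one | CCOC1=CC(=O)CC1
F2 | step 3 | 3-(prop-2-en-1-yl)cyclopent-2-en-1-one | C=CCC1=CC(=O)CC1
F3 | step 3 | dimethyl{[(3R)-3-methyl-3-(prop-2-en-1-yl)cyclopent-1-en-1-yl]oxy}aluminium | C=CC[C@@]1(C)CCC(O[Al](C)C)=C1
F4 | step 3 | (3R)-2-(1-hydroxy-3-methylbut-3-en-1-yl)-3-methyl-3-(prop-2-en-1-yl)cyclopentan-1-one | C=CC[C@@]1(C)CCC(=O)C1C(O)CC(C)=C
F5 | step 12 | (3R,3aR,8aR)-3,3a-epoxy-6,8a-dimethyl-3-(propan-2-yl)-1,2,3,3a,8,8a-hexahydroazulen-4(5H)-one | CC1=CC[C@@]2(C)CC[C@]3(C(C)C)O[C@]23C(=O)C1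
F6 | step 12 | (3R,3aR,8aR)-3-hydroxy-6,8a-dimethyl-3-(propan-2-yl)-1,2,3,3a,8,8a-hexahydroazulen-4(5H)-one | CC1=CC[C@@]2(C)CC[C@@](O)(C(C)C)[C@@H]2C(=O)C1
F7 | step 4 | 2-[(1R)-2-(dimethoxyphosphoryl)-3-hydroxy-1-methylcyclopentyl]ethan-1-ol | OCC[C@@]1(C)CCC(O)C1P(=O)(OC)OC
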